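**Plan**
Retrosynthesis: cut the two O–CH3 bonds; then the ring bond between the carbon bearing the unsubstituted indol-3-yl group and the neighbouring ring C=O (Dieckmann closure); then an enol-lactone C–O bond and the bond between the carbon bearing the 7-prenylindol-3-yl group and the other ring C=O (crossed Claisen). This leaves two indol-3-ylpyruvate units, which go back to 7-bromoindole (aryl–prenyl bond, indole C3–CH2 bond) and N-Boc-indole-3-carbaldehyde (exocyclic C=C bond).
Enabling feature: the six quinone carbons are two ArCH2–C(=O)–CO2R units joined head to tail. Each indolyl-bearing ring carbon is a former benzylic CH2, each C–OMe a former keto carbon, each ring C=O a former carboxyl carbon, so the acidic benzylic C–H of one unit lies 1,6 to the ester carbon of the other, as in the presumed biosynthesis.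
Forward: Stille prenylation, C3 alkylation with a nitrosoalkene and deoximation give the nucleophilic pyruvate ester; a Wittig reaction gives the second unit as an arylidene dioxolanone (temporary ring: masked enol plus activated carboxyl).
Crossed Claisen acylation with lactonisation gives a pyran-2,5-dione; methoxide then opens it, closes the carbocycle and removes Boc; double O-methylation ends the route.
Stereochemistry: the target has no stereocentre and no configurational double bond; the C=C and C=N geometries of intermediates are of no consequence.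

Key step: step 7

Remark: the pyruvate ester and the open-chain tricarbonyl esters are drawn as one keto/enol tautomer each although they will be tautomeric mixtures, and the oxime is used as formed, without regard to its C=N geometry.

**Step 1**
Reactants: 1 7-bromo-1H-indole; 2 tributyl(3-methylbut-2-en-1-yl)stannane
Product: 3 7-(3-methylbut-2-en-1-yl)-1H-indole
Conditions: Pd(PPh3)4 (5 mol %), LiCl, DMF, 100 °C
Reagents that add atoms: none
Why: Stille coupling of an aryl bromide with an allylstannane on zerovalent palladium, in which transfer through the unhindered CH2 terminus should give the linear prenyl arene and the free N–H is tolerated.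

**Step 2**
Reactants: 3 7-(3-methylbut-2-en-1-yl)-1H-indole; 4 ethyl 3-bromo-2-(hydroxyimino)propanoate
Product: 6 ethyl 2-(hydroxyimino)-3-[7-(3-methylbut-2-en-1-yl)-1H-indol-3-yl]propanoate, via ethyl 2-nitrosoacrylate 5 (not isolated)
Conditions: Na2CO3, CH2Cl2, rt
Reagents that add atoms: none
Why: base-induced 1,4-elimination of HBr gives the nitrosoalkene, which is attacked by indole C3 (conjugate addition or formal hetero-Diels–Alder reaction, then rearomatisation), a known C3 alkylation of indoles by alpha-halo oximes that the much less nucleophilic prenyl alkene should not disturb.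

**Step 3**
Reactants: 6 ethyl 2-(hydroxyimino)-3-[7-(3-methylbut-2-en-1-yl)-1H-indol-3-yl]propanoate
Product: 7 ethyl 3-[7-(3-methylbut-2-en-1-yl)-1H-indol-3-yl]-2-oxopropanoate
Conditions: TiCl3 (aq.), NH4OAc, THF/H2O, 0 °C to rt, N2
Reagents that add atoms: water O
Why: reductive deoximation, in which trivalent titanium cleaves the N–O bond to the N–H imine and this hydrolyses to the alpha-keto ester under buffered conditions that spare indole and prenyl.

**Step 4**
Reactants: 8 2,2-dimethyl-1,3-dioxolan-4-one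
Product: 10 (2,2-dimethyl-5-oxo-1,3-dioxolan-4-yl)triphenylphosphonium bromide, via 5-bromo-2,2-dimethyl-1,3-dioxolan-4-one 9 (not isolated)
Conditions: NBS, AIBN (cat.), CCl4, reflux; then PPh3, PhMe, rt
Reagents that add atoms: N-bromosuccinimide O=C1CCC(=O)N1Br; triphenylphosphine c1ccc(cc1)P(c1ccccc1)c1ccccc1
Why: radical (Wohl–Ziegler) bromination of the C–H flanked by ring oxygen and carbonyl, then SN2 quaternisation of PPh3 by the reactive alpha-bromo lactone.

**Step 5**
Reactants: 10 (2,2-dimethyl-5-oxo-1,3-dioxolan-4-yl)triphenylphosphonium bromide; 11 tert-butyl 3-formyl-1H-indole-1-carboxylate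
Product: 13 tert-butyl 3-[(Z)-(2,2-dimethyl-5-oxo-1,3-dioxolan-4-ylidene)methyl]-1H-indole-1-carboxylate, via dioxolanone phosphorus ylide 12 (not isolated)
Conditions: Et3N, PhMe, 80 °C
Reagents that add atoms: none
Why: Wittig olefination with an ester-stabilised ylide, made reliable by the N-Boc group that removes the vinylogous-amide deactivation of the aldehyde; the Z alkene (aryl syn to ring oxygen) is expected but its geometry is not needed later.

**Step 6**
Reactants: 7 ethyl 3-[7-(3-methylbut-2-en-1-yl)-1H-indol-3-yl]-2-oxopropanoate; 13 tert-butyl 3-[(Z)-(2,2-dimethyl-5-oxo-1,3-dioxolan-4-ylidene)methyl]-1H-indole-1-carboxylate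
Product: 15 tert-butyl 3-{(Z)-[5-hydroxy-4-(7-(3-methylbut-2-en-1-yl)-1H-indol-3-yl)-3,6-dioxo-3,6-dihydro-2H-pyran-2-ylidene]methyl}-1H-indole-1-carboxylate, via open-chain trioxo ester 14 (not isolated)
Conditions: LiN(SiMe3)2 (1.05 equiv), THF, −78 °C; add 13, −78 °C to rt; 1 M HCl work-up
Reagents that add atoms: none
Why: Proposed new method: the chelated lithium enolate of 7 should attack the acetal-ester carbonyl of 13 through its benzylic carbon, collapse of the tetrahedral intermediate with irreversible loss of acetone then unveils the enolate oxygen of the second unit, and this oxygen closes on the ethyl ester to the six-membered enol lactone; the closest known reaction type is the crossed Claisen acylation of lithium ester enolates by 5-arylidene-2,2-dimethyl-1,3-dioxolan-4-ones followed by lactonisation to 5-arylidenetetronic acids, extended here to an alpha-keto ester enolate and a six-membered lactone.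

**Step 7**
Reactants: 15 tert-butyl 3-{(Z)-[5-hydroxy-4-(7-(3-methylbut-2-en-1-yl)-1H-indol-3-yl)-3,6-dioxo-3,6-dihydro-2H-pyran-2-ylidene]methyl}-1H-indole-1-carboxylate
Product: 18 2,5-dihydroxy-3-(1H-indol-3-yl)-6-[7-(3-methylbut-2-en-1-yl)-1H-indol-3-yl]cyclohexa-2,5-diene-1,4-dione, via open-chain methyl ester 16 (not isolated), via N-Boc dihydroxyquinone 17 (not isolated)
Conditions: NaOMe (5 equiv), MeOH/THF, 0 to 50 °C, Ar; then 1 M HCl
Reagents that add atoms: none
Why: Methoxide opens the enol lactone at its carbonyl to give methyl ester 16 and the enolate of the keto group next to the CH that bears the Boc-indolyl group; the enolate carbon attacks the ester carbonyl, methoxide leaves, and enolisation gives the dihydroxyquinone dianion, while methoxide also removes the N-Boc group as tert-butyl methyl carbonate. The closest known reaction type is the Dieckmann condensation, specifically the alkoxide-induced isomerisation of 6-arylidene-3-hydroxy-4-arylpyran-2,5-diones to 2,5-dihydroxy-3,6-diaryl-1,4-benzoquinones, and the step copies the head-to-tail Claisen/Dieckmann dimerisation of two arylpyruvate units in the presumed biosynthesis. The carbocycle closes in the 6-(enolendo)-exo-trig mode. No stereocentre is formed. The step needs C- over O-acylation, six- over five-membered closure (aldol on the neighbouring keto carbon) and no retro-Claisen scrambling; O-acylation only regenerates 15 reversibly, the acidic methine of the 7-prenylindolyl unit is deprotonated so that its two flanking carbonyls are masked as an enolate, the five-membered alternative would be a disfavoured 5-(enolendo)-exo-trig closure, and the quinone dianion is a thermodynamic sink.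

**Step 8**
Reactants: 18 2,5-dihydroxy-3-(1H-indol-3-yl)-6-[7-(3-methylbut-2-en-1-yl)-1H-indol-3-yl]cyclohexa-2,5-diene-1,4-dione
Product: 19 2,5-dimethoxy-3-(1H-indol-3-yl)-6-[7-(3-methylbut-2-en-1-yl)-1H-indol-3-yl]cyclohexa-2,5-diene-1,4-dione
Conditions: Me2SO4 (2.5 equiv), K2CO3, acetone, rt to 40 °C
Reagents that add atoms: dimethyl sulfate COS(=O)(=O)OC
Why: O-alkylation of the two vinylogous-acid hydroxyl groups as their potassium salts, which should give the 2,5-dimethoxy-para-quinone as for related 2,5-dihydroxy-3,6-diarylquinones, while the far less acidic indole N–H groups are not deprotonated by K2CO3 and stay unmethylated.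

**Compound list**
1 | 7-bromo-1H-indole | Brc1cccc2cc[nH]c12 | starting material
2 | tributyl(3-methylbut-2-en-1-yl)stannane | CCCC[Sn](CCCC)(CCCC)CC=C(C)C | starting material
3 | 7-(3-methylbut-2-en-1-yl)-1H-indole | CC(C)=CCc1cccc2cc[nH]c12 | intermediate
4 | ethyl 3-bromo-2-(hydroxyimino)propanoate | CCOC(=O)C(CBr)=NO | starting material
5 | ethyl 2-nitrosoprop-2-enoate | CCOC(=O)C(=C)N=O | intermediate
6 | ethyl 2-(hydroxyimino)-3-[7-(3-methylbut-2-en-1-yl)-1H-indol-3-yl]propanoate | CCOC(=O)C(Cc1c[nH]c2c(CC=C(C)C)cccc12)=NO | intermediate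
7 | ethyl 3-[7-(3-methylbut-2-en-1-yl)-1H-indol-3-yl]-2-oxopropanoate | CCOC(=O)C(=O)Cc1c[nH]c2c(CC=C(C)C)cccc12 | intermediate
8 | 2,2-dimethyl-1,3-dioxolan-4-one | CC1(C)OCC(=O)O1 | starting material
9 | 5-bromo-2,2-dimethyl-1,3-dioxolan-4-one (racemic) | CC1(C)OC(Br)C(=O)O1 | intermediate
10 | (2,2-dimethyl-5-oxo-1,3-dioxolan-4-yl)triphenylphosphonium bromide (racemic) | CC1(C)OC([P+](c2ccccc2)(c2ccccc2)c2ccccc2)C(=O)O1.[Br-] | intermediate
11 | tert-butyl 3-formyl-1H-indole-1-carboxylate | CC(C)(C)OC(=O)n1cc(C=O)c2ccccc12 | starting material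
12 | 2,2-dimethyl-5-(triphenyl-λ5-phosphanylidene)-1,3-dioxolan-4-one | CC1(C)OC(=P(c2ccccc2)(c2ccccc2)c2ccccc2)C(=O)O1 | intermediate
13 | tert-butyl 3-[(Z)-(2,2-dimethyl-5-oxo-1,3-dioxolan-4-ylidene)methyl]-1H-indole-1-carboxylate | CC1(C)OC(=O)/C(=C/c2cn(C(=O)OC(C)(C)C)c3ccccc23)O1 | intermediate
14 | ethyl 6-[1-(tert-butoxycarbonyl)-1H-indol-3-yl]-2-hydroxy-3-[7-(3-methylbut-2-en-1-yl)-1H-indol-3-yl]-4,5-dioxohex-2-enoate (enol tautomer, configuration not fixed) | CCOC(=O)C(O)=C(c1c[nH]c2c(CC=C(C)C)cccc12)C(=O)C(=O)Cc1cn(C(=O)OC(C)(C)C)c2ccccc12 | intermediate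
15 | tert-butyl 3-{(Z)-[5-hydroxy-4-(7-(3-methylbut-2-en-1-yl)-1H-indol-3-yl)-3,6-dioxo-3,6-dihydro-2H-pyran-2-ylidene]methyl}-1H-indole-1-carboxylate | O=C1O/C(=C\c2cn(C(=O)OC(C)(C)C)c3ccccc23)C(=O)C(c2c[nH]c3c(CC=C(C)C)cccc23)=C1O | intermediate
16 | methyl 6-[1-(tert-butoxycarbonyl)-1H-indol-3-yl]-2-hydroxy-3-[7-(3-methylbut-2-en-1-yl)-1H-indol-3-yl]-4,5-dioxohex-2-enoate (enol tautomer, configuration not fixed) | COC(=O)C(O)=C(c1c[nH]c2c(CC=C(C)C)cccc12)C(=O)C(=O)Cc1cn(C(=O)OC(C)(C)C)c2ccccc12 | intermediate
17 | tert-butyl 3-{2,5-dihydroxy-4-[7-(3-methylbut-2-en-1-yl)-1H-indol-3-yl]-3,6-dioxocyclohexa-1,4-dien-1-yl}-1H-indole-1-carboxylate | OC1=C(c2cn(C(=O)OC(C)(C)C)c3ccccc23)C(=O)C(O)=C(c2c[nH]c3c(CC=C(C)C)cccc23)C1=O | intermediate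
18 | 2,5-dihydroxy-3-(1H-indol-3-yl)-6-[7-(3-methylbut-2-en-1-yl)-1H-indol-3-yl]cyclohexa-2,5-diene-1,4-dione | OC1=C(c2c[nH]c3ccccc23)C(=O)C(O)=C(c2c[nH]c3c(CC=C(C)C)cccc23)C1=O | intermediate
19 | 2,5-dimethoxy-3-(1H-indol-3-yl)-6-[7-(3-methylbut-2-en-1-yl)-1H-indol-3-yl]cyclohexa-2,5-diene-1,4-dione | COC1=C(c2c[nH]c3ccccc23)C(=O)C(OC)=C(c2c[nH]c3c(CC=C(C)C)cccc23)C1=O | target

**Step count and risks**
Total steps: 8. Longest linear sequence: 6 (steps 1, 2, 3, 6, 7, 8).

Steps most likely to fail:

1. Step 6 (proposed new method). The ambident pyruvate enolate may acylate on oxygen, add in conjugate fashion to the arylidene, or react too slowly with the dioxolanone; premature carbocyclisation in the same flask would be harmless, since it gives 17. The fallback uses known chemistry, sets out from 3 and 11 and comes back at 16. Copper-catalysed C3–H insertion of methyl diazoacetate (Cu(OTf)2, CH2Cl2) into 3 should give methyl 2-[7-(3-methylbut-2-en-1-yl)-1H-indol-3-yl]acetate F1. Acylation of lithiated diethyl (methoxymethyl)phosphonate (LiN(iPr)2, THF, −78 °C) by F1 gives diethyl {1-methoxy-2-oxo-3-[7-(3-methylbut-2-en-1-yl)-1H-indol-3-yl]propyl}phosphonate F2. Horner–Wadsworth–Emmons olefination of 11 with F2 (LiCl, DBU, MeCN) gives tert-butyl 3-{(1Z)-2-methoxy-4-[7-(3-methylbut-2-en-1-yl)-1H-indol-3-yl]-3-oxobut-1-en-1-yl}-1H-indole-1-carboxylate F3, whose only enolisable position is the CH2 next to the 7-prenylindole. Claisen condensation of F3 with dimethyl oxalate (LiN(SiMe3)2, THF) gives methyl (5Z)-6-[1-(tert-butoxycarbonyl)-1H-indol-3-yl]-2-hydroxy-5-methoxy-3-[7-(3-methylbut-2-en-1-yl)-1H-indol-3-yl]-4-oxohexa-2,5-dienoate F4. Mild aqueous acid (1 M HCl, THF, 40 °C) hydrolyses the methyl enol ether of F4 to 16, which is cyclised as in step 7.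

2. Step 7 (key step). Under methoxide the first Claisen bond may be reversed (fragmentation and statistical recombination), the five-membered aldol closure may compete, or the electron-rich dianion may degrade in base and air. The fallback sets out from 3 and comes back at 18. Acid-promoted conjugate addition of indole to 2,5-dichloro-1,4-benzoquinone (HCl, THF) gives 2,5-dichloro-3-(1H-indol-3-yl)benzene-1,4-diol F5, which DDQ oxidises to 2,5-dichloro-3-(1H-indol-3-yl)cyclohexa-2,5-diene-1,4-dione F6. A second conjugate addition, now of 3 at the only free ring position, gives 2,5-dichloro-3-(1H-indol-3-yl)-6-[7-(3-methylbut-2-en-1-yl)-1H-indol-3-yl]benzene-1,4-diol F7, oxidised by DDQ to 2,5-dichloro-3-(1H-indol-3-yl)-6-[7-(3-methylbut-2-en-1-yl)-1H-indol-3-yl]cyclohexa-2,5-diene-1,4-dione F8. NaOH in aqueous MeOH replaces both chlorides by addition–elimination and gives 18 after acidification.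

3. Step 1. Allylic transposition during transmetalation may deliver the branched 1,1-dimethylallyl isomer, and protodestannylation may consume the stannane. The fallback sets out from 1 and comes back at 3. N-Deprotonation with KH and bromine–lithium exchange with t-BuLi (THF, −78 °C) give 7-lithio-1-potassioindole F9, whose aryl carbanion is alkylated at the primary carbon of 1-bromo-3-methylbut-2-ene (SN2) to give 3 after aqueous NH4Cl work-up.

**Further compounds**
F1 | step 6 | methyl 2-[7-(3-methylbut-2-en-1-yl)-1H-indol-3-yl]acetate | COC(=O)Cc1c[nH]c2c(CC=C(C)C)cccc12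
F2 | step 6 | diethyl {1-methoxy-2-oxo-3-[7-(3-methylbut-2-en-1-yl)-1H-indol-3-yl]propyl}phosphonate (racemic) | CCOP(=O)(OCC)C(OC)C(=O)Cc1c[nH]c2c(CC=C(C)C)cccc12
F3 | step 6 | tert-butyl 3-{(1Z)-2-methoxy-4-[7-(3-methylbut-2-en-1-yl)-1H-indol-3-yl]-3-oxobut-1-en-1-yl}-1H-indole-1-carboxylate | CO/C(=C\c1cn(C(=O)OC(C)(C)C)c2ccccc12)C(=O)Cc1c[nH]c2c(CC=C(C)C)cccc12
F4 | step 6 | methyl (5Z)-6-[1-(tert-butoxycarbonyl)-1H-indol-3-yl]-2-hydroxy-5-methoxy-3-[7-(3-methylbut-2-en-1-yl)-1H-indol-3-yl]-4-oxohexa-2,5-dienoate | COC(=O)C(O)=C(c1c[nH]c2c(CC=C(C)C)cccc12)C(=O)/C(OC)=C/c1cn(C(=O)OC(C)(C)C)c2ccccc12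
F5 | step 7 | 2,5-dichloro-3-(1H-indol-3-yl)benzene-1,4-diol | Oc1cc(Cl)c(O)c(-c2c[nH]c3ccccc23)c1Cl
F6 | step 7 | 2,5-dichloro-3-(1H-indol-3-yl)cyclohexa-2,5-diene-1,4-dione | O=C1C=C(Cl)C(=O)C(c2c[nH]c3ccccc23)=C1Cl
F7 | step 7 | 2,5-dichloro-3-(1H-indol-3-yl)-6-[7-(3-methylbut-2-en-1-yl)-1H-indol-3-yl]benzene-1,4-diol | Oc1c(Cl)c(-c2c[nH]c3ccccc23)c(O)c(Cl)c1-c1c[nH]c2c(CC=C(C)C)cccc12
F8 | step 7 | 2,5-dichloro-3-(1H-indol-3-yl)-6-[7-(3-methylbut-2-en-1-yl)-1H-indol-3-yl]cyclohexa-2,5-diene-1,4-dione | O=C1C(Cl)=C(c2c[nH]c3ccccc23)C(=O)C(Cl)=C1c1c[nH]c2c(CC=C(C)C)cccc12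
F9 | step 1 | 7-lithio-1-potassioindole | [Li]c1cccc2cc[n-]c12.[K+]
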